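Readings and results come from a simulation for substances that don't exist, and the scatter is random.

No earlier run stands at 1 mol% of free catalyst, so the best time of the flask cannot be read from either table.

common to all: starting material 0.0010 M
- red: second substrate 0.50 equiv; free catalyst 1.4 mol%; run made earlier
- green: second substrate 0.50 equiv; free catalyst 2.2 mol%; run made earlier
- flask: second substrate 0.500 equiv; free catalyst 1 mol%; time 6.0 min

| run | time / min | target / % | starting material / % |
|---|---|---|---|
| red | 0.833 | 52.5 | 44.8 |
| red | 1.33 | 71.4 | 23.7 |
| red | 2.00 | 82.3 | 7.5 |
| red | 2.50 | 81.6 | 2.6 |
| red | 4.00 | 71.6 | 0 |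
| red | 6.00 | 57.9 | 0.2 |
| green | 0.833 | 70.3 | 23.9 |
| green | 1.33 | 82.7 | 7.0 |
| green | 2.00 | 78.6 | 0.8 |
| green | 2.50 | 72.6 | 1.0 |
| green | 4.00 | 56.7 | 0 |
| green | 6.00 | 44.1 | 0.1 |

(standard deviation of a reading: 0.5 percentage points)

- the best time, 6.0 min at the latest, for target
- the amount of target, in percent of the starting material charged, at that time

But the red and green charges differ in the loading of free catalyst and not in starting material or second substrate. So, for these charges, we try a rule: equal loading times time gives an equal flask, which is what chemists call a normalised time axis. Red at 1.33 min and green at 0.833 min have nearly equal products, and they read 71.4% and 70.3% of target, 23.7% and 23.9% of starting material, against a scatter of 0.5 percentage points on each reading.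

The highest target reading is green's 82.7% at 1.33 min. That gives 2.93 min, our peak flask-time: the time of the highest target reading, multiplied by that run's loading and divided by the flask's loading. So we expect the flask to peak near 2.93 min, at about 82.7%, both read from a single reading and carrying its scatter.

The forecast says 3.1 min and 83%, on the ground that “Plotted against catalyst × time, the runs overlap”; its time is later than ours by 0.170 min.

The flask gives 3.12 min and 83.0%.

    starting material + free catalyst ⇌ catalyst intermediate A (K = 2800 L mol⁻¹, k = 7100 L mol⁻¹ s⁻¹)
    catalyst intermediate A → free catalyst + target (k = 1.50 s⁻¹)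
    second substrate + free catalyst ⇌ catalyst intermediate B (K = 9100 L mol⁻¹, k = 2800 L mol⁻¹ s⁻¹)
    catalyst intermediate B → free catalyst + second product (k = 5.30 s⁻¹)
    target + free catalyst ⇌ isomer of the product + free catalyst, rate k5*[free catalyst]*[target] forward; the back reaction follows from the equilibrium constant (K = 2.50, k = 160 L mol⁻¹ s⁻¹)
    starting material → decomposition product (k = 1.20 × 10⁻⁴ s⁻¹)

The neighbour flask with 0.25 mol% of free catalyst is reckoned the same way: the rule puts its peak at 11.7 min, later than the 6.0 min allowed. Its 6.0 min is worth a flask-time of 1.50 min, between the flask-times 1.17 min and 1.86 min of red's first two readings, and interpolating red's target readings there gives 61.6%. The neighbour flask gives 62.1% of target, with 32.7% of the starting material still unbound at 6.00 min.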